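**Plan**

Numbering: ring A (the methoxy-bearing benzene) has C1 (OMe), C2 (H), C3 (CH3), C4 (carbonyl carbon of ring C), C5 (diaryl ether O) and C6 (CH2OH); ring B (the phthalide benzene) has C1' (ether O), C2' (ester O), C3' (CH3), C4' (OH), C5' (lactone C=O) and C6' (lactol carbon); ring C is the seven-membered lactone.
Enabling feature: on ring A the ether oxygen (C5) and a one-carbon group (C6) sit on neighbouring carbons, with the C1 methoxy group flanking C6. This is the pattern left when a nucleophile and an electrophile add across the C5–C6 bond of a 3-methoxyaryne.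
Retrosynthetic cuts, in order: the lactol O–H (back to an (R)-configured 1-phenylethyl acetal), the ring C ester bond C(=O)–O(C2'), the C6 CH2OH (back to CO2H), then the C5–O(C1') ether bond and the C6–carboxyl bond together in one aryne/phenoxide/CO2 coupling.
Forward: ring A silyl triflate 12 (from 3-methoxy-5-methylphenol by two directed lithiations) and ring B phenol 21 (from 2-methylresorcinol) are joined without ring formation; the phthalide ring closes after deallylation, then ring C closes by lactonisation.
Stereochemistry: the only stereocentre (the lactol carbon on C6', R) is fixed after all rings exist, by equilibrating acetal exchange with (S)-1-phenylethanol, collection of the (R)-acetal and re-equilibration of its epimer; hydrogenolysis of the O–benzylic bonds then frees the lactol without touching the C–O bonds at that carbon.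

Key step: step 12

Assumption: the free lactol epimerises through ring–chain tautomerism in protic or basic media, so its (R) configuration is taken to persist only under neutral aprotic conditions and it is unmasked in the last step.

**Ring A**

Step 1
Reactants: 1 3-methoxy-5-methylphenol
Product: 2 3-methoxy-5-methylphenyl N-isopropylcarbamate
Conditions: i-PrNCO, Et3N (cat.), CH2Cl2, rt
Reagents that add atoms: isopropyl isocyanate, CC(C)N=C=O
Why: Base-catalysed addition of the phenol to the isocyanate gives an N-isopropyl carbamate, a strong director for ortho-lithiation that can later be removed under mild basic conditions.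

Step 2
Reactants: 2 3-methoxy-5-methylphenyl N-isopropylcarbamate
Product: 6 3-methoxy-5-methyl-2-(trimethylsilyl)phenyl N-isopropylcarbamate, via N-silyl carbamate 3 (not isolated), via aryllithium 4 (not isolated), via N-silyl arylsilane 5 (not isolated)
Conditions: TBSOTf, TMEDA, Et2O, 0 °C → rt; n-BuLi, TMEDA, −78 °C; TMSCl, −78 °C → rt; aq. NaHSO4
Reagents that add atoms: chlorotrimethylsilane, C[Si](C)(C)Cl
Why: After transient N-silylation, directed ortho-metalation takes place at the carbon between the carbamate and methoxy groups (future C6), where both directors cooperate, and the aryllithium is silylated; aqueous acid then removes the N-silyl group.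

Step 3
Reactants: 6 3-methoxy-5-methyl-2-(trimethylsilyl)phenyl N-isopropylcarbamate
Product: 10 allyl 2-[(isopropylcarbamoyl)oxy]-4-methoxy-6-methyl-3-(trimethylsilyl)benzoate, via N-trimethylsilyl arylsilane 7 (not isolated), via aryllithium 8 (not isolated), via N-trimethylsilyl ester 9 (not isolated)
Conditions: Me3SiOTf, TMEDA, Et2O, 0 °C → rt; s-BuLi, TMEDA, −78 °C; ClCO2CH2CH=CH2, −78 °C; aq. NH4Cl, MeOH
Reagents that add atoms: allyl chloroformate, C=CCOC(Cl)=O
Why: Nitrogen is masked this time with the smaller, more water-labile trimethylsilyl group, so that a buffered work-up suffices for the ester-bearing arylsilane; with the site between the two oxygens blocked by silicon, the second directed ortho-metalation can only take the other ortho carbon (future C4), and acylation of the aryllithium by the chloroformate gives a di-ortho-substituted ester that resists a second addition.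

Step 4
Reactants: 10 allyl 2-[(isopropylcarbamoyl)oxy]-4-methoxy-6-methyl-3-(trimethylsilyl)benzoate
Product: 12 allyl 4-methoxy-6-methyl-2-(trifluoromethanesulfonyloxy)-3-(trimethylsilyl)benzoate, via phenol 11 (not isolated)
Conditions: Et2NH, DBU, MeCN, 40 °C; then PhNTf2, 40 °C
Reagents that add atoms: N-phenylbis(trifluoromethanesulfonimide), O=S(=O)(N(c1ccccc1)S(=O)(=O)C(F)(F)F)C(F)(F)F
Why: DBU induces E1cB loss of isopropyl isocyanate (trapped by diethylamine), and the liberated phenoxide is triflated in the same flask, so the acid-sensitive aryl–silicon bond is never exposed to acid.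

**Ring B**

Step 5
Reactants: 13 2-methylresorcinol
Product: 14 2,4-dihydroxy-3-methylbenzoic acid
Conditions: KHCO3, CO2 (1 atm), H2O, 100 °C; then aq. HCl
Reagents that add atoms: carbon dioxide, O=C=O
Why: Kolbe–Schmitt carboxylation of the resorcinol anion occurs ortho to a hydroxyl group, and the two open ortho positions are equivalent, so a single acid results.

Step 6
Reactants: 14 2,4-dihydroxy-3-methylbenzoic acid
Product: 15 allyl 2,4-dihydroxy-3-methylbenzoate
Conditions: allyl bromide, KHCO3, DMF, 40 °C
Reagents that add atoms: allyl bromide, C=CCBr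
Why: KHCO3 deprotonates only the carboxylic acid, so SN2 alkylation gives the allyl ester and leaves both phenols free.

Step 7
Reactants: 15 allyl 2,4-dihydroxy-3-methylbenzoate
Product: 16 allyl 5-formyl-2,4-dihydroxy-3-methylbenzoate
Conditions: MgCl2, Et3N, (CH2O)n, MeCN, reflux; aq. HCl
Reagents that add atoms: formaldehyde (as paraformaldehyde), C=O
Why: The magnesium-mediated ortho-formylation of phenols (Casnati–Skattebøl reaction) delivers formaldehyde only ortho to a phenoxide, and position 5 of the benzoate, next to the 4-hydroxyl, is the only free ortho position; this formyl group serves as a masked hydroxyl.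

Step 8
Reactants: 16 allyl 5-formyl-2,4-dihydroxy-3-methylbenzoate
Product: 17 allyl 2,4-bis(allyloxy)-5-formyl-3-methylbenzoate
Conditions: allyl bromide, K2CO3, DMF, 60 °C
Reagents that add atoms: allyl bromide, C=CCBr
Why: Williamson alkylation of both hydrogen-bonded phenols under carbonate in DMF caps the oxygens on C2' and C4', so the only oxygen later set free on this ring is the one on C1'.

Step 9
Reactants: 17 allyl 2,4-bis(allyloxy)-5-formyl-3-methylbenzoate
Product: 19 allyl 2,4-bis(allyloxy)-5-hydroxy-3-methylbenzoate, via aryl formate 18 (not isolated)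
Conditions: mCPBA, CH2Cl2, 0 °C → rt; then Et3N, MeOH, rt
Reagents that add atoms: 3-chloroperoxybenzoic acid, OOC(=O)c1cccc(Cl)c1
Why: Baeyer–Villiger oxidation of this ortho,para-dialkoxybenzaldehyde proceeds by aryl migration faster than epoxidation of the terminal allyl groups, and mild methanolysis of the aryl formate frees the C1' hydroxyl without transesterifying the benzoate.

Step 10
Reactants: 19 allyl 2,4-bis(allyloxy)-5-hydroxy-3-methylbenzoate
Product: 20 allyl 2,4-bis(allyloxy)-6-formyl-5-hydroxy-3-methylbenzoate
Conditions: MgCl2, Et3N, (CH2O)n, MeCN, reflux; aq. HCl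
Reagents that add atoms: formaldehyde (as paraformaldehyde), C=O
Why: The same phenoxide-directed ortho-formylation can only reach the last open ring position (C6'), which lies ortho to the free C1' hydroxyl.

Step 11
Reactants: 20 allyl 2,4-bis(allyloxy)-6-formyl-5-hydroxy-3-methylbenzoate
Product: 21 allyl 2,4-bis(allyloxy)-6-(dimethoxymethyl)-5-hydroxy-3-methylbenzoate
Conditions: HC(OMe)3, MeOH, PPTS (cat.), rt; Et3N quench
Reagents that add atoms: trimethyl orthoformate, COC(OC)OC; methanol, CO
Why: Acid-catalysed acetalisation with the orthoformate as water scavenger masks the aldehyde, which would otherwise trap the aryl anion of the coupling, and the basic quench protects the labile ortho-hydroxy acetal.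

**Coupling**

Step 12
Reactants: 21 allyl 2,4-bis(allyloxy)-6-(dimethoxymethyl)-5-hydroxy-3-methylbenzoate; 12 allyl 4-methoxy-6-methyl-2-(trifluoromethanesulfonyloxy)-3-(trimethylsilyl)benzoate
Product: 25 3-[(allyloxy)carbonyl]-2-{2,4-bis(allyloxy)-5-[(allyloxy)carbonyl]-6-(dimethoxymethyl)-3-methylphenoxy}-6-methoxy-4-methylbenzoic acid, via potassium phenoxide 22 (not isolated), via aryne 23 (not isolated), via arylpotassium adduct 24 (not isolated)
Conditions: KH, THF, 0 °C; then 12, KF, 18-crown-6, CO2 (1 atm), THF, 0 °C → rt; cold aq. KH2PO4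
Reagents that add atoms: carbon dioxide, O=C=O
Why: Proposed new method: fluoride strips the silyl group from 12 and triflate leaves to give aryne 23, the preformed potassium phenoxide 22 adds to C5, and the aryl anion 24 that appears at C6 is intercepted by dissolved CO2, so the C5–O ether bond and the C6–carboxyl bond arise in a single operation. The nearest known reaction types are the three-component union of arynes with nitrogen nucleophiles and CO2 to give ortho-substituted benzoic acids and the metal-free O-arylation of hindered phenols by arynes; pairing a phenoxide with CO2 in this way is the untested part. No ring closes and no stereocentre forms. Addition must occur at C5 and not at C6: the in-plane, inductively withdrawing C–O bond of the C1 methoxy group makes the remote aryne carbon C5 the electrophilic one and stabilises the charge building at C6, while the C4 ester, bound through carbon, pulls the other way only weakly. Carboxylation must also beat protonation and acyl attack, which is why the phenoxide is made with KH so that no O–H remains, THF replaces an acidic nitrile solvent, the C6' aldehyde is masked as its acetal, every ring B carbon is substituted so that only oxygen can bond, and neither ester carbonyl can be reached by the aryl anion through a small-ring transition state. Since aryne capture involves no crowded metal centre, this diaryl ether with four ortho substituents, a poor substrate for copper or palladium coupling, should be accessible.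

**Endgame**

Step 13
Reactants: 25 diaryl ether acid (C6 CO2H)
Product: 27 diaryl ether benzylic alcohol (C6 CH2OH; other groups as in 25), via acyl chloride 26 (not isolated)
Conditions: 1-chloro-N,N,2-trimethylprop-1-en-1-amine, CH2Cl2, 0 °C → rt; then NaBH4, THF–diglyme, 0 °C
Reagents that add atoms: none
Why: The chloroenamine converts the hindered acid into its chloride without releasing HCl, so the acetal survives, and NaBH4 reduces the acyl chloride to the primary alcohol while the hindered allyl benzoates are left alone.

Step 14
Reactants: 27 diaryl ether benzylic alcohol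
Product: 29 diaryl ether benzyl ether (C6 CH2OBn), via sodium alkoxide 28 (not isolated)
Conditions: NaH, THF–DMF, 0 °C; BnBr, Bu4NI (cat.), 0 °C → rt
Reagents that add atoms: benzyl bromide, BrCc1ccccc1
Why: Williamson etherification of the primary alkoxide protects the CH2OH group so that it cannot compete with the C2' phenol in the lactonisation or add to the oxocarbenium ion of the later acetal exchange.

Step 15
Reactants: 29 diaryl ether benzyl ether
Product: 31 racemic methoxyphthalide hydroxy acid (C4 CO2H, C2' OH, C4' OH, C5'/C6' as 3-methoxyphthalide), via deallylated diacid acetal 30 (not isolated)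
Conditions: Pd(PPh3)4 (cat.), morpholine, THF, rt; citrate buffer (pH 4) work-up; then PPTS (cat.), 4 Å MS, CH2Cl2, rt
Reagents that add atoms: none
Why: Tsuji–Trost deallylation with zerovalent palladium and morpholine as allyl acceptor removes all four allyl groups at once, and under mild acid the freed C5' acid displaces methanol from the neighbouring acetal in a five-membered closure, giving a pseudo-ester that masks the C5' acid for the next step.

Step 16
Reactants: 31 racemic methoxyphthalide hydroxy acid
Product: 32 racemic depsidone methoxyphthalide (ring C closed; C6 CH2OBn; C4' OH; methyl acetal at the lactol carbon)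
Conditions: DCC, DMAP (cat.), CH2Cl2 (0.005 M), rt
Reagents that add atoms: none
Why: Carbodiimide (Steglich) activation of the only free acid, on C4, and attack of the C2' phenol closes the seven-membered lactone, the established ring closure of depsidones from 2-(2-hydroxyaryloxy)benzoic acids, while high dilution suppresses intermolecular esters.

Step 17
Reactants: 32 racemic depsidone methoxyphthalide
Product: 34 depsidone (R)-acetal (lactol carbon R, bearing the (S)-1-phenylethoxy group; C6 CH2OBn), via (S)-acetal epimer 33 (not isolated)
Conditions: (S)-1-phenylethanol, PPTS (cat.), 5 Å MS, toluene, 70 °C; chromatography on silica gel; the epimer-enriched remainder re-equilibrated under the same conditions without purification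
Reagents that add atoms: (S)-1-phenylethanol, C[C@H](O)c1ccccc1
Why: Acid-catalysed transacetalisation of the pseudo-ester, driven by uptake of methanol on the sieves, attaches a hydrogenolysable chiral alkoxy group; both acetal epimers form and interconvert through the oxocarbenium ion under these conditions, so collecting the (R)-acetal 34 and returning epimer 33 to the equilibrium funnels the material into the diastereomer with the (R) lactol carbon, assigned against the (S)-auxiliary.

Step 18
Reactants: 34 depsidone (R)-acetal
Product: 35 target, CNP0367167.1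
Conditions: H2 (1 atm), Pd/C (10% palladium on carbon), EtOAc, rt, stopped at the calculated uptake
Reagents that add atoms: none
Why: Hydrogenolysis cleaves the unhindered O–CH2Ph and O–CH(CH3)Ph bonds far faster than the benzylic C–O bonds on the crowded rings A and B, so the lactol carbon keeps both of its C–O bonds and its (R) configuration while the benzylic alcohol and the lactol are set free under neutral aprotic conditions.

**Compound list**

1 | 3-methoxy-5-methylphenol | COc1cc(C)cc(O)c1 | starting material
2 | 3-methoxy-5-methylphenyl N-isopropylcarbamate | COc1cc(C)cc(OC(=O)NC(C)C)c1 | intermediate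
3 | 3-methoxy-5-methylphenyl N-(tert-butyldimethylsilyl)-N-isopropylcarbamate | COc1cc(C)cc(OC(=O)N(C(C)C)[Si](C)(C)C(C)(C)C)c1 | intermediate
4 | 2-lithio derivative of 3 (lithium between carbamate oxygen and methoxy group) | COc1cc(C)cc(OC(=O)N(C(C)C)[Si](C)(C)C(C)(C)C)c1[Li] | intermediate
5 | 3-methoxy-5-methyl-2-(trimethylsilyl)phenyl N-(tert-butyldimethylsilyl)-N-isopropylcarbamate | COc1cc(C)cc(OC(=O)N(C(C)C)[Si](C)(C)C(C)(C)C)c1[Si](C)(C)C | intermediate
6 | 3-methoxy-5-methyl-2-(trimethylsilyl)phenyl N-isopropylcarbamate | COc1cc(C)cc(OC(=O)NC(C)C)c1[Si](C)(C)C | intermediate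
7 | 3-methoxy-5-methyl-2-(trimethylsilyl)phenyl N-isopropyl-N-(trimethylsilyl)carbamate | COc1cc(C)cc(OC(=O)N(C(C)C)[Si](C)(C)C)c1[Si](C)(C)C | intermediate
8 | 6-lithio derivative of 7 (lithium between carbamate oxygen and methyl-bearing carbon) | COc1cc(C)c([Li])c(OC(=O)N(C(C)C)[Si](C)(C)C)c1[Si](C)(C)C | intermediate
9 | allyl 2-{[N-isopropyl-N-(trimethylsilyl)carbamoyl]oxy}-4-methoxy-6-methyl-3-(trimethylsilyl)benzoate | COc1cc(C)c(C(=O)OCC=C)c(OC(=O)N(C(C)C)[Si](C)(C)C)c1[Si](C)(C)C | intermediate
10 | allyl 2-[(isopropylcarbamoyl)oxy]-4-methoxy-6-methyl-3-(trimethylsilyl)benzoate | COc1cc(C)c(C(=O)OCC=C)c(OC(=O)NC(C)C)c1[Si](C)(C)C | intermediate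
11 | allyl 2-hydroxy-4-methoxy-6-methyl-3-(trimethylsilyl)benzoate | COc1cc(C)c(C(=O)OCC=C)c(O)c1[Si](C)(C)C | intermediate
12 | allyl 4-methoxy-6-methyl-2-(trifluoromethanesulfonyloxy)-3-(trimethylsilyl)benzoate (ring A silyl triflate) | COc1cc(C)c(C(=O)OCC=C)c(OS(=O)(=O)C(F)(F)F)c1[Si](C)(C)C | intermediate
13 | 2-methylresorcinol | Cc1c(O)cccc1O | starting material
14 | 2,4-dihydroxy-3-methylbenzoic acid | Cc1c(O)ccc(C(=O)O)c1O | intermediate
15 | allyl 2,4-dihydroxy-3-methylbenzoate | C=CCOC(=O)c1ccc(O)c(C)c1O | intermediate
16 | allyl 5-formyl-2,4-dihydroxy-3-methylbenzoate | C=CCOC(=O)c1cc(C=O)c(O)c(C)c1O | intermediate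
17 | allyl 2,4-bis(allyloxy)-5-formyl-3-methylbenzoate | C=CCOC(=O)c1cc(C=O)c(OCC=C)c(C)c1OCC=C | intermediate
18 | allyl 2,4-bis(allyloxy)-5-(formyloxy)-3-methylbenzoate | C=CCOC(=O)c1cc(OC=O)c(OCC=C)c(C)c1OCC=C | intermediate
19 | allyl 2,4-bis(allyloxy)-5-hydroxy-3-methylbenzoate | C=CCOC(=O)c1cc(O)c(OCC=C)c(C)c1OCC=C | intermediate
20 | allyl 2,4-bis(allyloxy)-6-formyl-5-hydroxy-3-methylbenzoate | C=CCOC(=O)c1c(C=O)c(O)c(OCC=C)c(C)c1OCC=C | intermediate
21 | allyl 2,4-bis(allyloxy)-6-(dimethoxymethyl)-5-hydroxy-3-methylbenzoate (ring B phenol) | C=CCOC(=O)c1c(C(OC)OC)c(O)c(OCC=C)c(C)c1OCC=C | intermediate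
22 | potassium phenoxide of 21 | [K+].[O-]c1c(OCC=C)c(C)c(OCC=C)c(C(=O)OCC=C)c1C(OC)OC | intermediate
23 | allyl 2,3-didehydro-4-methoxy-6-methylbenzoate (aryne, formal triple bond C5–C6) | COC1=CC(C)=C(C(=O)OCC=C)C#C1 | intermediate
24 | arylpotassium adduct (ring B aryloxy on C5, potassium on C6) | COc1cc(C)c(C(=O)OCC=C)c(Oc2c(OCC=C)c(C)c(OCC=C)c(C(=O)OCC=C)c2C(OC)OC)c1[K] | intermediate
25 | 3-[(allyloxy)carbonyl]-2-{2,4-bis(allyloxy)-5-[(allyloxy)carbonyl]-6-(dimethoxymethyl)-3-methylphenoxy}-6-methoxy-4-methylbenzoic acid | COc1cc(C)c(C(=O)OCC=C)c(Oc2c(OCC=C)c(C)c(OCC=C)c(C(=O)OCC=C)c2C(OC)OC)c1C(=O)O | intermediate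
26 | acyl chloride of 25 (C6 COCl) | COc1cc(C)c(C(=O)OCC=C)c(Oc2c(OCC=C)c(C)c(OCC=C)c(C(=O)OCC=C)c2C(OC)OC)c1C(Cl)=O | intermediate
27 | diaryl ether benzylic alcohol (C6 CH2OH; C4 and C5' allyl esters; C2' and C4' allyl ethers; C6' dimethyl acetal) | COc1cc(C)c(C(=O)OCC=C)c(Oc2c(OCC=C)c(C)c(OCC=C)c(C(=O)OCC=C)c2C(OC)OC)c1CO | intermediate
28 | sodium alkoxide of 27 | COc1cc(C)c(C(=O)OCC=C)c(Oc2c(OCC=C)c(C)c(OCC=C)c(C(=O)OCC=C)c2C(OC)OC)c1C[O-].[Na+] | intermediate
29 | diaryl ether benzyl ether (C6 CH2OBn; otherwise as 27) | COc1cc(C)c(C(=O)OCC=C)c(Oc2c(OCC=C)c(C)c(OCC=C)c(C(=O)OCC=C)c2C(OC)OC)c1COCc3ccccc3 | intermediate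
30 | deallylated diacid acetal (C4 CO2H, C5' CO2H, C2' OH, C4' OH, C6' dimethyl acetal, C6 CH2OBn) | COc1cc(C)c(C(=O)O)c(Oc2c(O)c(C)c(O)c(C(=O)O)c2C(OC)OC)c1COCc3ccccc3 | intermediate
31 | racemic methoxyphthalide hydroxy acid (C4 CO2H, C2' OH, C4' OH, C5'/C6' as 3-methoxyphthalide, C6 CH2OBn) | COc1cc(C)c(C(=O)O)c(Oc2c(O)c(C)c(O)c3c2C(OC)OC3=O)c1COCc4ccccc4 | intermediate
32 | racemic depsidone methoxyphthalide (ring C closed, C6 CH2OBn, C4' OH, methyl acetal at the lactol carbon) | COc1cc(C)c2c(c1COCc4ccccc4)Oc5c(c(C)c(O)c3c5C(OC)OC3=O)OC2=O | intermediate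
33 | depsidone (S)-acetal, lactol-carbon epimer of 34 (re-equilibrated) | COc1cc(C)c2c(c1COCc4ccccc4)Oc5c(c(C)c(O)c3c5[C@@H](O[C@@H](C)c6ccccc6)OC3=O)OC2=O | intermediate
34 | depsidone (R)-acetal (lactol carbon R with (S)-1-phenylethoxy group; C6 CH2OBn) | COc1cc(C)c2c(c1COCc4ccccc4)Oc5c(c(C)c(O)c3c5[C@H](O[C@@H](C)c6ccccc6)OC3=O)OC2=O | intermediate
35 | CNP0367167.1, depsidone lactol with (R) configuration at the lactol carbon | COc1cc(C)c2c(c1CO)Oc1c(c(C)c(O)c3c1[C@H](O)OC3=O)OC2=O | target

**Step count and risks**

Total steps: 18. Longest linear sequence: 14 steps (steps 5–18, from 2-methylresorcinol 13); ring A takes steps 1–4 and joins at step 12.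

Step 12 is the riskiest. The aryl anion may be protonated before it meets CO2, giving the ether without the carboxyl carbon on C6. The phenoxide may add at C6 if the steric and inductive influence of the C4 ester outweighs the methoxy bias. Reversible carbonation of the phenoxide may slow the addition until aryne decomposition wins. The fallback, by known chemistry, sets out from phenol 21 and returns at alcohol 27; it replaces the aryne by nucleophilic aromatic substitution on a ring A fluoride that already carries the one-carbon group on C6. Commercial 1-fluoro-3-methoxy-5-methylbenzene would be lithiated between fluorine and methoxy (n-BuLi, THF, −78 °C) to 2-fluoro-6-methoxy-4-methylphenyllithium F1 and quenched with DMF to give 2-fluoro-6-methoxy-4-methylbenzaldehyde F2. Acetalisation (HC(OMe)3, MeOH, PPTS) would give the dimethyl acetal F3. A second lithiation ortho to fluorine (s-BuLi, TMEDA, −78 °C) would give the aryllithium F4, and allyl chloroformate would convert it into allyl 3-(dimethoxymethyl)-2-fluoro-4-methoxy-6-methylbenzoate F5. Aqueous acetic acid would free the aldehyde to give allyl 2-fluoro-3-formyl-4-methoxy-6-methylbenzoate F6, whose fluorine is activated by two ortho carbonyl groups. Phenol 21 (K2CO3, DMF, 60 °C) would displace fluoride to give the diaryl ether aldehyde F7, and NaBH4 (THF–MeOH, 0 °C) would reduce the aldehyde to 27.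

Step 17 may fail because the two acetal epimers equilibrate to a mixture with no useful bias and do not separate, or because the secondary benzylic alcohol condenses with itself or racemises under the acid before exchange is complete. The fallback sets out from 32 and returns at target 35; it replaces the auxiliary by enantiomer separation. Exchange with benzyl alcohol (PPTS, 5 Å MS, toluene, 70 °C) would give the racemic depsidone benzyl acetal F8. Preparative chromatography on a chiral stationary phase would give the depsidone (R)-benzyl acetal F9, and the unwanted enantiomer would be racemised by the same acid and recycled. Hydrogenolysis under the conditions of step 18 would give 35.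

Step 10 may fail because formylation at the crowded carbon between the hydroxyl and the ester is slow, so that decomposition of formaldehyde or loss of the allyl ester takes over. The fallback sets out from phenol 19 and returns at aldehyde 20; it replaces the electrophilic formylation by a directed magnesiation. MOMCl and i-Pr2NEt would give the methoxymethyl ether F10. TMPMgCl·LiCl (THF, 0 °C → rt) would deprotonate the only ring C–H, flanked by the ester and the acetal-type ether, to give the arylmagnesium chloride F11. DMF would give the formyl methoxymethyl ether F12, and HCl in MeOH at rt would remove the methoxymethyl group to give 20.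

**Further compounds**

F1 | step 12 | 2-fluoro-6-methoxy-4-methylphenyllithium | COc1cc(C)cc(F)c1[Li]
F2 | step 12 | 2-fluoro-6-methoxy-4-methylbenzaldehyde | COc1cc(C)cc(F)c1C=O
F3 | step 12 | 2-(dimethoxymethyl)-1-fluoro-3-methoxy-5-methylbenzene | COc1cc(C)cc(F)c1C(OC)OC
F4 | step 12 | 6-lithio derivative of F3 (lithium between fluorine and methyl-bearing carbon) | COc1cc(C)c([Li])c(F)c1C(OC)OC
F5 | step 12 | allyl 3-(dimethoxymethyl)-2-fluoro-4-methoxy-6-methylbenzoate | COc1cc(C)c(C(=O)OCC=C)c(F)c1C(OC)OC
F6 | step 12 | allyl 2-fluoro-3-formyl-4-methoxy-6-methylbenzoate | COc1cc(C)c(C(=O)OCC=C)c(F)c1C=O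
F7 | step 12 | diaryl ether aldehyde (as 25 with CHO in place of CO2H on C6) | COc1cc(C)c(C(=O)OCC=C)c(Oc2c(OCC=C)c(C)c(OCC=C)c(C(=O)OCC=C)c2C(OC)OC)c1C=O
F8 | step 17 | racemic depsidone benzyl acetal (OCH2Ph on the lactol carbon, C6 CH2OBn) | COc1cc(C)c2c(c1COCc4ccccc4)Oc5c(c(C)c(O)c3c5C(OCc6ccccc6)OC3=O)OC2=O
F9 | step 17 | depsidone (R)-benzyl acetal | COc1cc(C)c2c(c1COCc4ccccc4)Oc5c(c(C)c(O)c3c5[C@H](OCc6ccccc6)OC3=O)OC2=O
F10 | step 10 | allyl 2,4-bis(allyloxy)-5-(methoxymethoxy)-3-methylbenzoate | C=CCOC(=O)c1cc(OCOC)c(OCC=C)c(C)c1OCC=C
F11 | step 10 | 6-(chloromagnesio) derivative of F10 | C=CCOC(=O)c1c([Mg]Cl)c(OCOC)c(OCC=C)c(C)c1OCC=C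
F12 | step 10 | allyl 2,4-bis(allyloxy)-6-formyl-5-(methoxymethoxy)-3-methylbenzoate | C=CCOC(=O)c1c(C=O)c(OCOC)c(OCC=C)c(C)c1OCC=C
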